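**Retrosynthetic overview**

1. The target 15 comes from aryl bromide 12 (Heck reaction, then DIBAL-H, for the (E)-3-hydroxypropenyl chain at C5); 12 comes from the trans ester 9 by taking C3–CO2Me down to C3–CH3.
2. Ester 9 comes from (2S)-flavanone 6 by an oxidative 6→5 ring contraction: arene carbon C4a shifts from the ring carbonyl C4 to C3, and C4 leaves the ring to become the future C3 methyl carbon.
3. Flavanone 6 comes from chromone 4 and arylboronic acid 5 (catalytic asymmetric conjugate addition sets C2); 4 comes from acetophenone 2, made from commercial 1.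
4. Enabling feature: in the dihydrofuran ring O1–C2–C3–C3a–C7a, C3 carries both the arene carbon C3a and an exocyclic one-carbon group (the CH3). This array is C4a–C4(=O)–C3 of a chroman-4-one after a 1,2-shift of C4a; the C2(aryl)–O1 unit is flavanone C2–O1 and passes through unchanged.
5. Ring order: both benzene rings are bought; the pyranone ring is closed in step 2 and contracted to the dihydrofuran in step 4.

Key step: step 4

Remark (assumption): benzofuran numbering (O1, C2, C3, C3a, C4–C7, C7a) and chromanone numbering (O1, C2, C3, C4, C4a, C5–C8, C8a) are used. The (R)-pyridine-oxazoline ligand in step 3 is assumed to deliver the aryl group to the face that gives (2S)-6; if the sense proved opposite, the mirror-image ligand would be used.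

**Step 1**
Reactants: 1 1-(2-hydroxy-3-methoxyphenyl)ethan-1-one
Product: 2 1-(5-bromo-2-hydroxy-3-methoxyphenyl)ethan-1-one
Conditions: NBS (1.05 equiv), MeCN, 0 °C to rt
Reagents that add atoms: N-bromosuccinimide, O=C1CCC(=O)N1Br
Why: Electrophilic aromatic bromination; the free OH directs para (C5), the acetyl group directs meta to the same carbon, and both positions ortho to OH are blocked, so a single regioisomer is expected.

**Step 2**
Reactants: 2 1-(5-bromo-2-hydroxy-3-methoxyphenyl)ethan-1-one
Product: 4 6-bromo-8-methoxy-4H-chromen-4-one, via enaminone 3 (not isolated)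
Conditions: Me2NCH(OMe)2, toluene, 100 °C; then conc. HCl, CH2Cl2, 40 °C
Reagents that add atoms: N,N-dimethylformamide dimethyl acetal, COC(OC)N(C)C
Why: Condensation of the acetyl CH3 with the amide acetal gives the enaminone, and acid then promotes 6-endo addition of the phenol OH to the β-carbon with loss of dimethylamine (enaminone route to chromones), closing the pyranone ring.

**Step 3**
Reactants: 4 6-bromo-8-methoxy-4H-chromen-4-one; 5 (3,4-dimethoxyphenyl)boronic acid
Product: 6 (2S)-6-bromo-2-(3,4-dimethoxyphenyl)-8-methoxychroman-4-one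
Conditions: Pd(OCOCF3)2 (5 mol %), (R)-t-BuPyOx (6 mol %), NH4PF6 (30 mol %), H2O (5 equiv), ClCH2CH2Cl, 60 °C
Reagents that add atoms: none
Why: Pd(II)/pyridine-oxazoline-catalysed asymmetric conjugate addition of an arylboronic acid to a chromone (aryl–Pd addition across C2=C3, then protonolysis of the Pd enolate); the tert-butyl group of the ligand shields one face of the bound enone so that C2 should form as S, the aryl bromide is inert to Pd(II), and the non-basic medium avoids retro-oxa-Michael racemization.

**Step 4**
Reactants: 6 (2S)-6-bromo-2-(3,4-dimethoxyphenyl)-8-methoxychroman-4-one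
Product: 9 methyl (2S,3S)-5-bromo-2-(3,4-dimethoxyphenyl)-7-methoxy-2,3-dihydro-1-benzofuran-3-carboxylate, via enol ether 7 (not isolated), via iodane ketal 8 (not isolated)
Conditions: PhI(OAc)2 (1.1 equiv), conc. H2SO4 (0.5 equiv), HC(OMe)3, rt; aq. NaHCO3 work-up
Reagents that add atoms: trimethyl orthoformate, COC(OC)OC (ester OCH3); water, O (ester carbonyl oxygen, on work-up)
Why: Iodine(III)-mediated oxidative ring contraction of a flavanone in trimethyl orthoformate (the hypervalent-iodine counterpart of the thallium(III) nitrate rearrangement): acid and HC(OMe)3 convert 6 into enol ether 7, PhI(OAc)2 attacks its nucleophilic C3 anti to the equatorial C2 aryl group while methanol caps C4, and the resulting 2,3-trans λ3-iodanyl ketal 8 has C3 turned from donor into acceptor, so that two formerly nucleophilic carbons (enol carbon C3 and arene carbon C4a) can be joined. The five-membered ring is closed by a suprafacial 1,2-shift of C4a from C4 to C3 through a bridged arenium (phenonium-type, formally 3-exo-trig) transition structure with loss of PhI, and the expelled C4 leaves as a dimethoxycarbenium ion that water converts into the methyl ester on work-up. C2 is not touched and keeps the S configuration from step 3; the new centre C3 is set by anti addition of iodine relative to the aryl group followed by inversion at C3 during the shift, which places CO2Me trans to the aryl group (2S,3S), also the thermodynamically preferred epimer. The step needs ring contraction to win over the C2→C3 shift of the electron-rich dimethoxyphenyl ring (isoflavone), dehydrogenation (flavone) and simple α-methoxylation: the equatorial C3–I bond of 8 is antiperiplanar only to the ring bond C4–C4a and not to the equatorial C2–aryl bond, and the two methoxy groups on C4 make it the best cation-accepting terminus. The acidic, non-basic medium should prevent ring opening of 6 to the chalcone, so the enantiomeric purity is carried through.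

**Step 5**
Reactants: 9 methyl (2S,3S)-5-bromo-2-(3,4-dimethoxyphenyl)-7-methoxy-2,3-dihydro-1-benzofuran-3-carboxylate
Product: 10 [(2S,3R)-5-bromo-2-(3,4-dimethoxyphenyl)-7-methoxy-2,3-dihydro-1-benzofuran-3-yl]methanol
Conditions: DIBAL-H (2.5 equiv), CH2Cl2, −78 to 0 °C; Rochelle salt work-up
Reagents that add atoms: none
Why: DIBAL-H reduction of the ester to the primary alcohol at low temperature leaves the aryl bromide and both stereocentres untouched (the C3 descriptor becomes R only through the change in substituent priority).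

**Step 6**
Reactants: 10 [(2S,3R)-5-bromo-2-(3,4-dimethoxyphenyl)-7-methoxy-2,3-dihydro-1-benzofuran-3-yl]methanol
Product: 11 [(2S,3R)-5-bromo-2-(3,4-dimethoxyphenyl)-7-methoxy-2,3-dihydro-1-benzofuran-3-yl]methyl 4-methylbenzenesulfonate
Conditions: TsCl (1.3 equiv), Et3N, DMAP (cat.), CH2Cl2, 0 °C to rt
Reagents that add atoms: p-toluenesulfonyl chloride, Cc1ccc(S(=O)(=O)Cl)cc1
Why: Sulfonylation of a primary alcohol turns OH into a leaving group without involving either stereocentre.

**Step 7**
Reactants: 11 [(2S,3R)-5-bromo-2-(3,4-dimethoxyphenyl)-7-methoxy-2,3-dihydro-1-benzofuran-3-yl]methyl 4-methylbenzenesulfonate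
Product: 12 (2S,3S)-5-bromo-2-(3,4-dimethoxyphenyl)-7-methoxy-3-methyl-2,3-dihydro-1-benzofuran
Conditions: LiEt3BH (2 equiv), THF, 0 °C to rt
Reagents that add atoms: none
Why: SN2 displacement of the primary tosylate by the strongly nucleophilic, weakly basic hydride of LiEt3BH should give the C3 methyl group; the aryl bromide is not expected to react and no bond to a stereocentre is broken.

**Step 8**
Reactants: 12 (2S,3S)-5-bromo-2-(3,4-dimethoxyphenyl)-7-methoxy-3-methyl-2,3-dihydro-1-benzofuran; 13 ethyl acrylate
Product: 14 ethyl (E)-3-[(2S,3S)-2-(3,4-dimethoxyphenyl)-7-methoxy-3-methyl-2,3-dihydro-1-benzofuran-5-yl]prop-2-enoate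
Conditions: Pd2(dba)3 (2.5 mol %), [HP(t-Bu)3]BF4 (10 mol %), Cy2NMe, dioxane, 80 °C
Reagents that add atoms: none
Why: Mizoroki–Heck reaction; the bulky electron-rich phosphine allows oxidative addition of the electron-rich aryl bromide, and syn insertion followed by syn β-hydride elimination should give the E-cinnamate.

**Step 9**
Reactants: 14 ethyl (E)-3-[(2S,3S)-2-(3,4-dimethoxyphenyl)-7-methoxy-3-methyl-2,3-dihydro-1-benzofuran-5-yl]prop-2-enoate
Product: 15 (E)-3-[(2S,3S)-2-(3,4-dimethoxyphenyl)-7-methoxy-3-methyl-2,3-dihydro-1-benzofuran-5-yl]prop-2-en-1-ol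
Conditions: DIBAL-H (2.5 equiv), CH2Cl2, −78 °C; Rochelle salt work-up
Reagents that add atoms: none
Why: 1,2-Reduction of the α,β-unsaturated ester by DIBAL-H at −78 °C should give the allylic alcohol with the E double bond and the trans-dihydrobenzofuran intact.

**Compound list**

1 | 1-(2-hydroxy-3-methoxyphenyl)ethan-1-one | CC(=O)c1cccc(OC)c1O | starting material
2 | 1-(5-bromo-2-hydroxy-3-methoxyphenyl)ethan-1-one | CC(=O)c1cc(Br)cc(OC)c1O | intermediate
3 | (E)-1-(5-bromo-2-hydroxy-3-methoxyphenyl)-3-(dimethylamino)prop-2-en-1-one (enaminone, formed in the flask) | CN(C)/C=C/C(=O)c1cc(Br)cc(OC)c1O | intermediate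
4 | 6-bromo-8-methoxy-4H-chromen-4-one | O=c1ccoc2c(OC)cc(Br)cc12 | intermediate
5 | (3,4-dimethoxyphenyl)boronic acid | COc1ccc(B(O)O)cc1OC | starting material
6 | (2S)-6-bromo-2-(3,4-dimethoxyphenyl)-8-methoxychroman-4-one | COc1ccc([C@H]2Oc3c(OC)cc(Br)cc3C(=O)C2)cc1OC | intermediate
7 | (2S)-6-bromo-2-(3,4-dimethoxyphenyl)-4,8-dimethoxy-2H-chromene (enol ether, formed in the flask) | COc1ccc([C@H]2Oc3c(OC)cc(Br)cc3C(OC)=C2)cc1OC | intermediate
8 | 2,3-trans-3-[acetoxy(phenyl)-λ3-iodanyl]-6-bromo-2-(3,4-dimethoxyphenyl)-4,4,8-trimethoxychromane (iodane ketal, formed in the flask) | COc1ccc([C@H]2Oc3c(OC)cc(Br)cc3C(OC)(OC)[C@@H]2I(OC(C)=O)c4ccccc4)cc1OC | intermediate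
9 | methyl (2S,3S)-5-bromo-2-(3,4-dimethoxyphenyl)-7-methoxy-2,3-dihydro-1-benzofuran-3-carboxylate (2,3-trans) | COc1ccc([C@H]2Oc3c(OC)cc(Br)cc3[C@@H]2C(=O)OC)cc1OC | intermediate
10 | [(2S,3R)-5-bromo-2-(3,4-dimethoxyphenyl)-7-methoxy-2,3-dihydro-1-benzofuran-3-yl]methanol (2,3-trans) | COc1ccc([C@H]2Oc3c(OC)cc(Br)cc3[C@@H]2CO)cc1OC | intermediate
11 | [(2S,3R)-5-bromo-2-(3,4-dimethoxyphenyl)-7-methoxy-2,3-dihydro-1-benzofuran-3-yl]methyl 4-methylbenzenesulfonate | COc1ccc([C@H]2Oc3c(OC)cc(Br)cc3[C@@H]2COS(=O)(=O)c4ccc(C)cc4)cc1OC | intermediate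
12 | (2S,3S)-5-bromo-2-(3,4-dimethoxyphenyl)-7-methoxy-3-methyl-2,3-dihydro-1-benzofuran (2,3-trans) | COc1ccc([C@H]2Oc3c(OC)cc(Br)cc3[C@@H]2C)cc1OC | intermediate
13 | ethyl acrylate | C=CC(=O)OCC | starting material
14 | ethyl (E)-3-[(2S,3S)-2-(3,4-dimethoxyphenyl)-7-methoxy-3-methyl-2,3-dihydro-1-benzofuran-5-yl]prop-2-enoate | COc1ccc([C@H]2Oc3c(OC)cc(/C=C/C(=O)OCC)cc3[C@@H]2C)cc1OC | intermediate
15 | (E)-3-[(2S,3S)-2-(3,4-dimethoxyphenyl)-7-methoxy-3-methyl-2,3-dihydro-1-benzofuran-5-yl]prop-2-en-1-ol (2,3-trans) | COc1ccc([C@H]2Oc3c(OC)cc(/C=C/CO)cc3[C@@H]2C)cc1OC | target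

**Step count and risks**

Total steps: 9. Longest linear sequence: 9 steps (1 → 15).

Steps most likely to fail:

1. Step 4 (key step). The oxidative shift may be diverted: migration of the electron-rich dimethoxyphenyl ring to C3, dehydrogenation of the pyranone ring, α-methoxylation without rearrangement, or oxidation of the veratryl ring by iodine(III). Fallback from 6 back to 9: the same 6→5 contraction would be run as a photochemical Wolff rearrangement, which creates no cationic centre next to the B ring. Flavanone 6 is deprotonated at −78 °C (LiHMDS, THF) and trapped with CF3CO2CH2CF3 to give the 3-trifluoroacetyl ketone F1. Detrifluoroacetylative diazo transfer (MsN3, Et3N, MeCN, H2O) then gives the 3-diazo ketone F2. Irradiation (300–350 nm, MeOH) extrudes N2 with 1,2-shift of C4a to C3, and the ketene adds methanol; protonation of the ester enol anti to the aryl group should give mainly the cis ester F3. Brief NaOMe/MeOH equilibration epimerizes C3 to the trans ester 9, where the route is rejoined.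

2. Step 3. Protodeboronation of the electron-rich boronic acid, slow turnover, or insufficient facial selectivity may limit yield or enantiomeric purity. Fallback from 2 back to 6: the flavanone would be built from the other direction. Claisen–Schmidt condensation of 2 with commercial 3,4-dimethoxybenzaldehyde (KOH, EtOH) gives the 2'-hydroxychalcone F4, which cyclizes by oxa-Michael addition (NaOAc, EtOH, reflux) to the racemic flavanone F5. Kinetic resolution by asymmetric transfer hydrogenation (Cp*RhCl(TsDPEN), HCO2H/Et3N) follows, with the catalyst enantiomer chosen so that the (2R)-ketone is reduced to the cis-flavan-4-ol F6. The unreacted (2S)-flavanone 6 is separated by chromatography and enters step 4.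

3. Step 7. Hydride displacement may be accompanied by E2 elimination to the exocyclic alkene and aromatization to the 3-methylbenzofuran, or by partial reduction of the C–Br bond. Fallback from 10 back to 12: the C–O bond would be cleaved by a radical instead of an SN2 process. Alcohol 10 is converted into the primary iodide F7 (I2, PPh3, imidazole, CH2Cl2) and reduced with Bu3SnH (1.1 equiv)/AIBN in benzene at 80 °C. Iodine abstraction from the primary alkyl iodide should be much faster than bromine abstraction from the aryl bromide, and the primary radical should be quenched to the methyl group of 12 before any neophyl-type shift.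

**Further compounds**

F1 | step 4 | (2S)-6-bromo-2-(3,4-dimethoxyphenyl)-8-methoxy-3-(2,2,2-trifluoroacetyl)chroman-4-one (C3 unassigned, enolized) | COc1ccc([C@H]2Oc3c(OC)cc(Br)cc3C(=O)C2C(=O)C(F)(F)F)cc1OC
F2 | step 4 | (2R)-6-bromo-3-diazo-2-(3,4-dimethoxyphenyl)-8-methoxychroman-4-one (same spatial arrangement at C2 as 6; descriptor changes by priority) | COc1ccc([C@H]2Oc3c(OC)cc(Br)cc3C(=O)C2=[N+]=[N-])cc1OC
F3 | step 4 | methyl (2S,3R)-5-bromo-2-(3,4-dimethoxyphenyl)-7-methoxy-2,3-dihydro-1-benzofuran-3-carboxylate (2,3-cis) | COc1ccc([C@H]2Oc3c(OC)cc(Br)cc3[C@H]2C(=O)OC)cc1OC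
F4 | step 3 | (E)-1-(5-bromo-2-hydroxy-3-methoxyphenyl)-3-(3,4-dimethoxyphenyl)prop-2-en-1-one | COc1ccc(/C=C/C(=O)c2cc(Br)cc(OC)c2O)cc1OC
F5 | step 3 | rac-6-bromo-2-(3,4-dimethoxyphenyl)-8-methoxychroman-4-one | COc1ccc(C2Oc3c(OC)cc(Br)cc3C(=O)C2)cc1OC
F6 | step 3 | (2R,4R)-6-bromo-2-(3,4-dimethoxyphenyl)-8-methoxychroman-4-ol (2,4-cis) | COc1ccc([C@@H]2Oc3c(OC)cc(Br)cc3[C@H](O)C2)cc1OC
F7 | step 7 | (2S,3S)-5-bromo-2-(3,4-dimethoxyphenyl)-3-(iodomethyl)-7-methoxy-2,3-dihydro-1-benzofuran (2,3-trans) | COc1ccc([C@H]2Oc3c(OC)cc(Br)cc3[C@@H]2CI)cc1OC
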